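**Retrosynthetic overview**

1. The target is a meso oxolane (O1, C2–C5). It is traced back to its bis-MOM ether, and the C3 methyl to a C3 ethyl ester (CO2Et → CH2OH → CH2OTs → CH3).
2. The C3 ester configuration (cis to the C4 methyl, trans to the C2 aryl) comes from base epimerisation after syn-hydrogenation of the C2=C3 bond of a 4,5-dihydrofuran-3-carboxylate.
3. Key disconnection: O1–C2(aryl)=C3 is the enol of an aryl ketone carrying an ester on C3, and C4(methyl)–C5(aryl) is an (E)-propenylarene. Cutting C3–C4 and C5–O1 gives an aroylacetate and a propenylarene, joined by Mn(OAc)3 oxidative (3+2) annulation.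
4. The aroylacetate comes from acetosyringone (MOM ether, then NaH/diethyl carbonate). The propenylarene comes from 4-allyl-2,6-dimethoxyphenol (MOM ether, then KOtBu isomerisation).
5. Ring order: both benzene rings are bought; the oxolane is the only ring formed, in step 5.

Key step: step 5

Remark: the target is meso (mirror plane through O1 and the midpoint of C3–C4), so the route is run racemic; the SMILES of the chiral intermediates 8–12 show one enantiomer. Ar = 3,5-dimethoxy-4-(methoxymethoxy)phenyl throughout.

**Route**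

Step 1
Reactants: 1 acetosyringone
Product: 2 1-[3,5-dimethoxy-4-(methoxymethoxy)phenyl]ethan-1-one
Conditions: MOMCl, iPr2NEt, CH2Cl2, 0 °C to rt
Reagents that add atoms: chloromethyl methyl ether (MOMCl), COCCl
Why: O-alkylation of the acidic syringyl phenol with the reactive α-chloro ether (Williamson-type acetal formation) should proceed despite the two flanking methoxy groups, and the ketone is untouched.

Step 2
Reactants: 2 1-[3,5-dimethoxy-4-(methoxymethoxy)phenyl]ethan-1-one; 3 diethyl carbonate
Product: 4 ethyl 3-[3,5-dimethoxy-4-(methoxymethoxy)phenyl]-3-oxopropanoate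
Conditions: NaH (2.5 equiv), THF, reflux; then AcOH, 0 °C
Reagents that add atoms: none
Why: Crossed Claisen condensation of the methyl ketone sodium enolate with the non-enolisable carbonate is driven to completion by deprotonation of the β-keto ester, and the MOM acetal is stable to base.

Step 3
Reactants: 5 4-allyl-2,6-dimethoxyphenol
Product: 6 5-allyl-1,3-dimethoxy-2-(methoxymethoxy)benzene
Conditions: MOMCl, iPr2NEt, CH2Cl2, 0 °C to rt
Reagents that add atoms: chloromethyl methyl ether (MOMCl), COCCl
Why: The same phenol O-alkylation as in step 1 masks the oxidation-prone phenol before base and oxidant are applied.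

Step 4
Reactants: 6 5-allyl-1,3-dimethoxy-2-(methoxymethoxy)benzene
Product: 7 (E)-1,3-dimethoxy-2-(methoxymethoxy)-5-(prop-1-en-1-yl)benzene
Conditions: KOtBu (0.3 equiv), DMSO, rt
Reagents that add atoms: none
Why: Base-mediated prototropic isomerisation of the allylarene through the benzylic allyl anion moves the alkene into conjugation and should give mainly the thermodynamically preferred E isomer; residual Z isomer is harmless in step 5.

Step 5
Reactants: 4 ethyl 3-[3,5-dimethoxy-4-(methoxymethoxy)phenyl]-3-oxopropanoate; 7 (E)-1,3-dimethoxy-2-(methoxymethoxy)-5-(prop-1-en-1-yl)benzene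
Product: 8 ethyl 4,5-trans-2,5-bis[3,5-dimethoxy-4-(methoxymethoxy)phenyl]-4-methyl-4,5-dihydrofuran-3-carboxylate (racemic; 4R,5R enantiomer drawn)
Conditions: Mn(OAc)3·2H2O (2.2 equiv), Cu(OAc)2·H2O (0.2 equiv), NaOAc, AcOH, 40 °C, N2
Reagents that add atoms: none
Why: Mn(OAc)3 (trivalent manganese) forms the manganese enolate of 4 and oxidises it to the electrophilic α-keto ester radical, which adds to the electron-rich alkene of 7 at the methyl-bearing carbon (C3–C4) and leaves a benzylic radical that Cu(OAc)2 (divalent copper) oxidises to the trialkoxyaryl-stabilised benzylic cation. The closest known reaction type is the Mn(OAc)3-mediated oxidative annulation of 1,3-dicarbonyl compounds with styrenes to 4,5-dihydrofurans. The oxolane ring closes in a polar step, by attack of the ketone (enol) oxygen on the benzylic cation (C5–O1), and loss of the remaining α-proton then gives the C2=C3 enol ether. C4 and C5 are formed racemic and their trans relation is set in this cation capture, where the C5 aryl group takes the side away from the C4 methyl; because the cation is planar the outcome should not depend on the E/Z purity of 7. The step needs radical attack at the alkene carbon remote from the aryl ring, which the stability of the benzylic radical and the polarity match secure, and O- rather than C-closure, which the geometry of the 1,3-dicarbonyl unit secures. The NaOAc buffer and the low temperature are chosen to spare the MOM acetals.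

Step 6
Reactants: 8 ethyl 4,5-trans-2,5-diaryl-4-methyl-4,5-dihydrofuran-3-carboxylate
Product: 9 ethyl 2,5-bis[3,5-dimethoxy-4-(methoxymethoxy)phenyl]-4-methyloxolane-3-carboxylate, C2 aryl/C3 ester cis, C3 ester/C4 methyl trans, C4 methyl/C5 aryl trans, the two aryl groups cis (racemic; 2S,3R,4R,5R enantiomer drawn)
Conditions: H2 (4 atm), 5% Rh/Al2O3, EtOAc, rt
Reagents that add atoms: none
Why: Heterogeneous catalytic hydrogenation adds both hydrogens syn to the tetrasubstituted β-alkoxyacrylate, expected from the face opposite the large C5 aryl group, which sets C2 (aryl cis to the C5 aryl) and provisionally C3; rhodium on alumina is chosen because it has little tendency to cleave benzylic C–O bonds.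

Step 7
Reactants: 9 the 2,3-cis-3,4-trans-4,5-trans oxolane ester
Product: 10 ethyl 2,5-bis[3,5-dimethoxy-4-(methoxymethoxy)phenyl]-4-methyloxolane-3-carboxylate, C2 aryl/C3 ester trans, C3 ester/C4 methyl cis, C4 methyl/C5 aryl trans (racemic; 2S,3S,4R,5R enantiomer drawn)
Conditions: NaOEt (0.3 equiv), EtOH, 50 °C
Reagents that add atoms: none
Why: Thermodynamic epimerisation through the ester enolate should move the ester from the side of the bulky C2 aryl group to the side of the smaller C4 methyl, which sets C3; C2, C4 and C5 carry no acidic hydrogen, and ring opening by β-elimination is the reverse of a 5-endo closure and should be slow.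

Step 8
Reactants: 10 the 2,3-trans-3,4-cis-4,5-trans oxolane ester
Product: 11 {2,5-bis[3,5-dimethoxy-4-(methoxymethoxy)phenyl]-4-methyloxolan-3-yl}methanol, 2,3-trans-3,4-cis-4,5-trans (racemic; 2S,3R,4R,5R enantiomer drawn)
Conditions: LiAlH4, THF, 0 °C
Reagents that add atoms: none
Why: Hydride reduction of the ester to the primary alcohol is faster than enolisation at 0 °C, so the C3 configuration is kept, and the MOM acetals and ring ether are inert.

Step 9
Reactants: 11 the oxolan-3-ylmethanol
Product: 12 {2,5-bis[3,5-dimethoxy-4-(methoxymethoxy)phenyl]-4-methyloxolan-3-yl}methyl 4-methylbenzenesulfonate, 2,3-trans-3,4-cis-4,5-trans (racemic)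
Conditions: TsCl, Et3N, DMAP (cat.), CH2Cl2, 0 °C to rt
Reagents that add atoms: p-toluenesulfonyl chloride (TsCl), Cc1ccc(cc1)S(Cl)(=O)=O
Why: Sulfonylation of the only free hydroxyl group activates the primary carbon for hydride displacement without touching a stereocentre.

Step 10
Reactants: 12 the primary tosylate
Product: 13 (2S,3S,4R,5R)-2,5-bis[3,5-dimethoxy-4-(methoxymethoxy)phenyl]-3,4-dimethyloxolane (meso)
Conditions: LiEt3BH, THF, 0 °C to 50 °C
Reagents that add atoms: none
Why: SN2 displacement of the β-branched primary tosylate by the highly nucleophilic triethylborohydride turns CH2OTs into the C3 methyl; the reaction takes place at the exocyclic carbon, so all four ring stereocentres are kept.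

Step 11
Reactants: 13 the bis-MOM ether
Product: 14 Fragransin B1, 4,4'-[(2S,3S,4R,5R)-3,4-dimethyloxolane-2,5-diyl]bis(2,6-dimethoxyphenol) (meso)
Conditions: HCl (cat.), MeOH, 40 °C
Reagents that add atoms: none
Why: Acid-catalysed acetal exchange with methanol frees both phenols; each aryl group already lies trans to its neighbouring methyl, so the reversible benzylic ionisation that syringyl ethers undergo in acid can only maintain this thermodynamic arrangement, and C3 and C4 are not acid-labile.

**Compound list**

1 | acetosyringone, 1-(4-hydroxy-3,5-dimethoxyphenyl)ethan-1-one | CC(=O)c1cc(OC)c(O)c(OC)c1 | starting material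
2 | 1-[3,5-dimethoxy-4-(methoxymethoxy)phenyl]ethan-1-one | CC(=O)c1cc(OC)c(OCOC)c(OC)c1 | intermediate
3 | diethyl carbonate | CCOC(=O)OCC | starting material
4 | ethyl 3-[3,5-dimethoxy-4-(methoxymethoxy)phenyl]-3-oxopropanoate | CCOC(=O)CC(=O)c1cc(OC)c(OCOC)c(OC)c1 | intermediate
5 | 4-allyl-2,6-dimethoxyphenol | C=CCc1cc(OC)c(O)c(OC)c1 | starting material
6 | 5-allyl-1,3-dimethoxy-2-(methoxymethoxy)benzene | C=CCc1cc(OC)c(OCOC)c(OC)c1 | intermediate
7 | (E)-1,3-dimethoxy-2-(methoxymethoxy)-5-(prop-1-en-1-yl)benzene | C/C=C/c1cc(OC)c(OCOC)c(OC)c1 | intermediate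
8 | ethyl 4,5-trans-2,5-bis[3,5-dimethoxy-4-(methoxymethoxy)phenyl]-4-methyl-4,5-dihydrofuran-3-carboxylate (racemic) | COCOc1c(OC)cc(C2=C(C(=O)OCC)[C@@H](C)[C@H](c3cc(OC)c(OCOC)c(OC)c3)O2)cc1OC | intermediate
9 | ethyl 2,3-cis-3,4-trans-4,5-trans-2,5-bis[3,5-dimethoxy-4-(methoxymethoxy)phenyl]-4-methyloxolane-3-carboxylate (racemic) | COc1cc([C@H]2O[C@@H](c3cc(OC)c(OCOC)c(OC)c3)[C@H](C)[C@H]2C(=O)OCC)cc(OC)c1OCOC | intermediate
10 | ethyl 2,3-trans-3,4-cis-4,5-trans-2,5-bis[3,5-dimethoxy-4-(methoxymethoxy)phenyl]-4-methyloxolane-3-carboxylate (racemic) | COc1cc([C@H]2O[C@@H](c3cc(OC)c(OCOC)c(OC)c3)[C@H](C)[C@@H]2C(=O)OCC)cc(OC)c1OCOC | intermediate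
11 | {2,3-trans-3,4-cis-4,5-trans-2,5-bis[3,5-dimethoxy-4-(methoxymethoxy)phenyl]-4-methyloxolan-3-yl}methanol (racemic) | COc1cc([C@H]2O[C@@H](c3cc(OC)c(OCOC)c(OC)c3)[C@H](C)[C@@H]2CO)cc(OC)c1OCOC | intermediate
12 | {2,3-trans-3,4-cis-4,5-trans-2,5-bis[3,5-dimethoxy-4-(methoxymethoxy)phenyl]-4-methyloxolan-3-yl}methyl 4-methylbenzenesulfonate (racemic) | COc1cc([C@H]2O[C@@H](c3cc(OC)c(OCOC)c(OC)c3)[C@H](C)[C@@H]2COS(=O)(=O)c4ccc(C)cc4)cc(OC)c1OCOC | intermediate
13 | (2S,3S,4R,5R)-2,5-bis[3,5-dimethoxy-4-(methoxymethoxy)phenyl]-3,4-dimethyloxolane (meso) | COc1cc([C@H]2O[C@@H](c3cc(OC)c(OCOC)c(OC)c3)[C@H](C)[C@@H]2C)cc(OC)c1OCOC | intermediate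
14 | Fragransin B1, 4,4'-[(2S,3S,4R,5R)-3,4-dimethyloxolane-2,5-diyl]bis(2,6-dimethoxyphenol) (meso) | COc1cc([C@H]2O[C@@H](c3cc(OC)c(O)c(OC)c3)[C@H](C)[C@@H]2C)cc(OC)c1O | target

**Step count**

Total: 11 steps. Longest linear sequence: 9 steps (steps 1, 2, 5–11; the branch through steps 3, 4, 5–11 is equally long).

**Steps most likely to fail**

1. Step 6. Hydrogen may be delivered to the other face of C2=C3 (anti to the adjacent C4 methyl and syn to the C5 aryl), so that C2 and C3 come out in the opposite sense. The fallback sets out from 8 and comes back at 14, and it moves the stereocontrol from base epimerisation at C3 to acid epimerisation at C2. The product of the other facial course is the 2,3-cis-3,4-cis-4,5-trans oxolane ester F1, whose ester already lies cis to the C4 methyl. It is therefore not treated with base, which would drive the ester trans to both neighbours. LiAlH4 should give the alcohol F2, TsCl/Et3N the tosylate F3, and LiEt3BH the 2,3-cis-3,4-cis-4,5-trans dimethyloxolane F4. HCl in MeOH at 50 °C then removes the MOM groups and, through the reversible benzylic cation (the known acid-mediated benzylic epimerisation of 2-aryloxolane lignans), turns the C2 aryl trans to the C3 methyl to give 14.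

2. Step 7. The equilibrium at C3 may not lie far enough on the side of the ester cis to the C4 methyl, or the base may open the ring by β-elimination and scramble C2. The fallback sets out from 8 and comes back at 14, and it sets the C3/C4 cis relation by syn-hydrogenation instead of by equilibration. DDQ in toluene at 80 °C should dehydrogenate 8 to the furan ester F5. Hydrogenation of F5 (H2, Rh/Al2O3, higher pressure) adds hydrogen across C4=C5 first, which puts the methyl and the C5 aryl on one face, so the second addition comes from the other face and gives the all-cis oxolane ester F6. LiAlH4, TsCl/Et3N and LiEt3BH then lead through the all-cis alcohol F7 and the all-cis tosylate F8 to the all-cis dimethyloxolane F9. HCl in MeOH at 50 °C removes the MOM groups and epimerises both benzylic centres to the arrangement with each aryl trans to its neighbouring methyl, which is 14.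

3. Step 5. The MOM acetals may be lost in warm acetic acid, or the trialkoxyarenes and the propenyl group may be oxidised by trivalent manganese to radical cations in competition with enolate oxidation. The fallback sets out from 4 and 7 and comes back at 8, and it replaces the one-electron oxidation by metal-carbene chemistry under neutral conditions. Diazo transfer to 4 (p-acetamidobenzenesulfonyl azide, Et3N, MeCN) should give the diazo keto ester F10. Rh2(OAc)4 (dirhodium tetraacetate, 1 mol%) in CH2Cl2 with 7 should give the donor–acceptor cyclopropane F11. Its bond between the aryl-bearing carbon and the diacyl carbon ionises readily, on gentle warming or with a trace of Sc(OTf)3, and the ketone oxygen recloses on the benzylic carbon (Cloke–Wilson ring expansion) to give the trans dihydrofuran 8.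

**Further compounds**

F1 | step 6 | ethyl 2,3-cis-3,4-cis-4,5-trans-2,5-bis[3,5-dimethoxy-4-(methoxymethoxy)phenyl]-4-methyloxolane-3-carboxylate (racemic) | COc1cc([C@@H]2O[C@@H](c3cc(OC)c(OCOC)c(OC)c3)[C@H](C)[C@@H]2C(=O)OCC)cc(OC)c1OCOC
F2 | step 6 | {2,3-cis-3,4-cis-4,5-trans-2,5-bis[3,5-dimethoxy-4-(methoxymethoxy)phenyl]-4-methyloxolan-3-yl}methanol (racemic) | COc1cc([C@@H]2O[C@@H](c3cc(OC)c(OCOC)c(OC)c3)[C@H](C)[C@@H]2CO)cc(OC)c1OCOC
F3 | step 6 | {2,3-cis-3,4-cis-4,5-trans-2,5-bis[3,5-dimethoxy-4-(methoxymethoxy)phenyl]-4-methyloxolan-3-yl}methyl 4-methylbenzenesulfonate (racemic) | COc1cc([C@@H]2O[C@@H](c3cc(OC)c(OCOC)c(OC)c3)[C@H](C)[C@@H]2COS(=O)(=O)c4ccc(C)cc4)cc(OC)c1OCOC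
F4 | step 6 | 2,3-cis-3,4-cis-4,5-trans-2,5-bis[3,5-dimethoxy-4-(methoxymethoxy)phenyl]-3,4-dimethyloxolane (racemic) | COc1cc([C@@H]2O[C@@H](c3cc(OC)c(OCOC)c(OC)c3)[C@H](C)[C@@H]2C)cc(OC)c1OCOC
F5 | step 7 | ethyl 2,5-bis[3,5-dimethoxy-4-(methoxymethoxy)phenyl]-4-methylfuran-3-carboxylate | CCOC(=O)c1c(C)c(-c2cc(OC)c(OCOC)c(OC)c2)oc1-c1cc(OC)c(OCOC)c(OC)c1
F6 | step 7 | ethyl all-cis-2,5-bis[3,5-dimethoxy-4-(methoxymethoxy)phenyl]-4-methyloxolane-3-carboxylate (racemic) | COc1cc([C@H]2O[C@@H](c3cc(OC)c(OCOC)c(OC)c3)[C@@H](C)[C@H]2C(=O)OCC)cc(OC)c1OCOC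
F7 | step 7 | {all-cis-2,5-bis[3,5-dimethoxy-4-(methoxymethoxy)phenyl]-4-methyloxolan-3-yl}methanol (racemic) | COc1cc([C@H]2O[C@@H](c3cc(OC)c(OCOC)c(OC)c3)[C@@H](C)[C@H]2CO)cc(OC)c1OCOC
F8 | step 7 | {all-cis-2,5-bis[3,5-dimethoxy-4-(methoxymethoxy)phenyl]-4-methyloxolan-3-yl}methyl 4-methylbenzenesulfonate (racemic) | COc1cc([C@H]2O[C@@H](c3cc(OC)c(OCOC)c(OC)c3)[C@@H](C)[C@H]2COS(=O)(=O)c4ccc(C)cc4)cc(OC)c1OCOC
F9 | step 7 | all-cis-2,5-bis[3,5-dimethoxy-4-(methoxymethoxy)phenyl]-3,4-dimethyloxolane (meso) | COc1cc([C@H]2O[C@@H](c3cc(OC)c(OCOC)c(OC)c3)[C@@H](C)[C@H]2C)cc(OC)c1OCOC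
F10 | step 5 | ethyl 2-diazo-3-[3,5-dimethoxy-4-(methoxymethoxy)phenyl]-3-oxopropanoate | CCOC(=O)C(=[N+]=[N-])C(=O)c1cc(OC)c(OCOC)c(OC)c1
F11 | step 5 | ethyl 1-[3,5-dimethoxy-4-(methoxymethoxy)benzoyl]-2-[3,5-dimethoxy-4-(methoxymethoxy)phenyl]-3-methylcyclopropane-1-carboxylate, aryl and methyl trans, mixture at C1 (racemic) | CCOC(=O)C1(C(=O)c2cc(OC)c(OCOC)c(OC)c2)[C@H](C)[C@H]1c1cc(OC)c(OCOC)c(OC)c1
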